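Monomer in chains is the product, and we want to know which flask holds the most of it at the end.

| flask | free monomer | initiator | temperature | remark | time |
|---|---|---|---|---|---|
| Wednesday's | 0.52 M | 10 mM | 5 °C | run made earlier |  |
| Monday's | 0.52 M | 16 mM | 35 °C | run made earlier |  |
| Saturday's | 1 M | 7.3 mM | 5 °C | run made earlier |  |
| theta | 0.52 M | 7.3 mM | 35 °C |  | 30 min |
| alpha | 0.52 M | 7.3 mM | 10 °C |  | 30 min |
| zeta | 0.52 M | 7.3 mM | 60 °C |  | 30 min |

| run | time / min | monomer in chains / % |
|---|---|---|
| Wednesday's | 20.0 | 0.9 |
| Wednesday's | 50.0 | 1.4 |
| Wednesday's | 120 | 3.3 |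
| Wednesday's | 180 | 4.9 |
| Monday's | 5.00 | 3.2 |
| Monday's | 12.0 | 6.7 |
| Monday's | 25.0 | 13.7 |
| Monday's | 40.0 | 21.9 |
| Saturday's | 20.0 | 0.4 |
| Saturday's | 50.0 | 1.1 |
| Saturday's | 120 | 3.0 |
| Saturday's | 180 | 4.8 |

(scatter of a reading: 0.3 percentage points)

* the best flask by amount of monomer in chains, in percent of the free monomer charged; "all alike" if 1.5 percentage points covers them all (theta / alpha / zeta / all alike)
* amount of monomer in chains at the end, in percent of the free monomer charged, theta
* amount of monomer in chains at the end, in percent of the free monomer charged, alpha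
* amount of monomer in chains at the end, in percent of the free monomer charged, zeta



We read each run through the monomer time τ: the time of a reading divided by minus the natural logarithm of the fraction of free monomer left. Its inverse is a pseudo-first-order constant. Monday's last reading gives 162 min.

Time comes first. By hand, a steady τ makes the yield climb with time along an exponential curve. Monday's readings fit a steady τ: the first gives 154 min, and a scatter of 0.3 percentage points on that small reading covers the gap to the last.

Initiator comes next. By hand we let τ go with the inverse square root of c(initiator), the order the forecast also takes. The readings can't prove this. Wednesday's run gives 3580 min and Saturday's 3660 min, but those runs differ in free monomer as well. Moved to 7.3 mM, Monday's τ becomes 240 min and Wednesday's becomes 4190 min.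

Temperature is last. Those two values give an apparent activation energy of 68.0 kJ mol⁻¹, as read from scattered readings. So τ is 2500 min for alpha and 32.7 min for zeta, the shortest of the flasks, though zeta stands beyond the temperatures of the runs. Our reckoning gives 11.8% for theta, 1.20% for alpha and 60.0% for zeta.

The forecast names zeta as best. It gives 11.4% (8.5% to 14.5%) for theta, 1.2% (0.8% to 1.8%) for alpha and 55% (33% to 73%) for zeta, warning of that last figure that “chain death or a ceiling would lower it”. Its zeta figure lies below ours. Still, its low end for zeta stands above its high ends for theta and alpha, so the choice of flask survives the width of its ranges.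

The flasks give 11.5% for theta, 1.25% for alpha and 56.6% for zeta, so zeta is best.

    initiator → 2 initiating radical (k = 3.40 × 10⁻⁵ s⁻¹, Ea = 115 kJ mol⁻¹)
    free monomer + initiating radical → growing radical + monomer in chains (k = 2.60 × 10⁶ M⁻¹ s⁻¹, Ea = 28.0 kJ mol⁻¹)
    free monomer + growing radical → monomer in chains + growing radical, rate k3*[growing radical]*[free monomer] (k = 25000 M⁻¹ s⁻¹, Ea = 15.0 kJ mol⁻¹)
    free monomer → decomposition product (k = 2.20 × 10⁻⁶ s⁻¹, Ea = 123 kJ mol⁻¹)
    2 growing radical → dead chain (k = 7.00 × 10⁸ M⁻¹ s⁻¹, Ea = 13.0 kJ mol⁻¹)
    (constants at 60 °C)

In zeta, c(growing radical) stands at 1.85 × 10⁻⁸ M after 15.0 min and 1.83 × 10⁻⁸ M after 30.0 min. Read back from its yield, zeta's τ is 35.9 min, against our 32.7 min and Monday's 162 min. Moved by the square root to a neighbour of zeta charged with 0.018 M of initiator, it becomes 22.9 min, which reckons to 73.0%. That neighbour holds 73.1% of monomer in chains.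

All runs were computed with constants of no real substance; the scatter is artificial.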